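**Retrosynthetic overview**
- Late stage: the C15 caffeate is attached by Steglich esterification with allyl-protected partners. The exocyclic C8=C17 alkene comes from reductive 1,3-transposition of a C17 allylic alcohol, itself made by allylic oxidation of a 7-ene 8-methyl precursor.
- Ring A is closed last, by forming C3–C4: Ireland–Claisen rearrangement of a cis-fused δ-lactone C19(=O)–O–C1 whose C1 carries a vinyl group (C2=C3). This sets quaternary C4 and releases the C19 acid; the C1=C2 alkene left behind is hydrogenated.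
- Enabling feature: on ring A the carboxyl carbon C19 (on C4) and ring carbon C1 are 1,4-related (C4–C5–C10–C1). The acid can therefore be tied back to C1 as a six-membered lactone across the cis C5–C10 fusion, which puts the ester enolate C4=C19 and the allyl unit C1–C2=C3 in a [3,3] array.
- Ring B is built first, by an endo Diels–Alder reaction of an (S)-citronellol-derived (E)-diene (C6–C9 plus the C11–C16 chain) with (R)-5-methyl-5,6-dihydro-2H-pyran-2-one (C1, C10, C5, C4, C18, C19). The C10 methyl is then added by lactone enolate alkylation.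
- Order of ring formation: ring B (cycloaddition), temporary lactone ring (transposed by vinyl addition, reduction and oxidative lactonisation), ring A (key step).

Key step: step 14

Remark: locants follow labdane numbering (C1–C10 ring carbons, C11–C16 side chain, C17 on C8, C18 methyl and C19 carboxyl on C4, C20 methyl on C10); β is the face of the C10 methyl; SC stands for (3S)-5-[(tert-butyldiphenylsilyl)oxy]-3-methylpentyl; the given descriptors are read as the cis-fused decalin with 5β-H, 9β-H (side chain α), 4β-CO2H and 13S, i.e. (4S,5S,9R,10R,13S).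

**Step 1**
Reactants: 1 (S)-citronellol [(S)-3,7-dimethyloct-6-en-1-ol]
Product: 2 (S)-tert-butyl[(3,7-dimethyloct-6-en-1-yl)oxy]diphenylsilane
Conditions: TBDPSCl, imidazole, DMF, rt
Reagents that add atoms: tert-butyl(chloro)diphenylsilane, CC(C)(C)[Si](Cl)(c1ccccc1)c1ccccc1
Why: Silyl ether protection of the primary alcohol with a group that should survive the organometallic, Lewis-acid and oxidative steps up to step 19; the C13 stereocentre is that of the starting material.

**Step 2**
Reactants: 2 (S)-tert-butyl[(3,7-dimethyloct-6-en-1-yl)oxy]diphenylsilane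
Product: 4 (S)-6-[(tert-butyldiphenylsilyl)oxy]-4-methylhexanal, via ozonide 3 (not isolated)
Conditions: O3, CH2Cl2, −78 °C; then PPh3, −78 °C to rt
Reagents that add atoms: ozone, [O-][O+]=O
Why: Ozonolysis of the trisubstituted alkene with reductive work-up gives the aldehyde whose carbonyl carbon becomes C9, the remote stereocentre being untouched.

**Step 3**
Reactants: 4 (S)-6-[(tert-butyldiphenylsilyl)oxy]-4-methylhexanal
Product: 5 (S,E)-8-[(tert-butyldiphenylsilyl)oxy]-2,6-dimethyloct-2-enal
Conditions: Ph3P=C(CH3)CHO, toluene, 90 °C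
Reagents that add atoms: 2-(triphenyl-λ5-phosphanylidene)propanal, CC(C=O)=P(c1ccccc1)(c1ccccc1)c1ccccc1
Why: Wittig reaction with a formyl-stabilised ylide, which should give the (E)-2-methyl-2-enal (chain trans to CHO) as expected for stabilised ylides.

**Step 4**
Reactants: 5 (S,E)-8-[(tert-butyldiphenylsilyl)oxy]-2,6-dimethyloct-2-enal
Product: 6 (S,E)-tert-butyl[(3,7-dimethylnona-6,8-dien-1-yl)oxy]diphenylsilane (diene C6=C7–C8(CH3)=C9–SC)
Conditions: Ph3PCH3Br, KOtBu, THF, 0 °C to rt
Reagents that add atoms: methyltriphenylphosphonium bromide, C[P+](c1ccccc1)(c1ccccc1)c1ccccc1.[Br-]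
Why: Wittig methylenation of the enal carbonyl gives the (E)-1,2-dialkyl diene with the C9 substituent in the outside position needed for the endo cycloaddition.

**Step 5**
Reactants: 7 methyl (S)-3-hydroxy-2-methylpropanoate
Product: 8 methyl (S)-3-[(tert-butyldimethylsilyl)oxy]-2-methylpropanoate
Conditions: TBSCl, imidazole, CH2Cl2, rt
Reagents that add atoms: tert-butyl(chloro)dimethylsilane, CC(C)(C)[Si](C)(C)Cl
Why: Silyl ether protection of the primary alcohol, which does not touch the α-stereocentre.

**Step 6**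
Reactants: 8 methyl (S)-3-[(tert-butyldimethylsilyl)oxy]-2-methylpropanoate
Product: 9 (S)-3-[(tert-butyldimethylsilyl)oxy]-2-methylpropanal
Conditions: iBu2AlH, CH2Cl2, −78 °C; aq potassium sodium tartrate
Reagents that add atoms: none
Why: Partial reduction of an ester to the aldehyde with iBu2AlH at low temperature; the configurationally labile α-methyl aldehyde is used crude and cold so that the stereocentre should be retained.

**Step 7**
Reactants: 9 (S)-3-[(tert-butyldimethylsilyl)oxy]-2-methylpropanal
Product: 10 methyl (R,Z)-5-[(tert-butyldimethylsilyl)oxy]-4-methylpent-2-enoate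
Conditions: (CF3CH2O)2P(O)CH2CO2Me, KN(SiMe3)2, 18-crown-6, THF, −78 °C
Reagents that add atoms: methyl 2-[bis(2,2,2-trifluoroethoxy)phosphoryl]acetate, COC(=O)CP(=O)(OCC(F)(F)F)OCC(F)(F)F
Why: Still–Gennari olefination (Z-selective Horner–Wadsworth–Emmons reaction) gives the cis enoate needed for ring closure, the α-stereocentre being retained at −78 °C (the descriptor changes only through priorities).

**Step 8**
Reactants: 10 methyl (R,Z)-5-[(tert-butyldimethylsilyl)oxy]-4-methylpent-2-enoate
Product: 12 (R)-5-methyl-5,6-dihydro-2H-pyran-2-one, via hydroxy ester 11 (not isolated)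
Conditions: camphorsulfonic acid (cat.), MeOH, rt; then toluene, 60 °C
Reagents that add atoms: none
Why: Acid-catalysed methanolysis of the silyl ether followed by lactonisation of the (Z)-δ-hydroxy enoate (transesterification to a six-membered ring); the stereocentre, now C4 carrying the future C18 methyl, is not involved.

**Step 9**
Reactants: 6 (S,E)-tert-butyl[(3,7-dimethylnona-6,8-dien-1-yl)oxy]diphenylsilane; 12 (R)-5-methyl-5,6-dihydro-2H-pyran-2-one
Product: 13 Diels–Alder lactone [cis-fused lactone C10–C1(=O)–O–C19H2–C4H(CH3)–C5 on ring B; ring B with C7=C8, 8-CH3 and 9α-SC; 4β-CH3; 5β-H; 9β-H; 10β-H]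
Conditions: EtAlCl2 (1.2 equiv), CH2Cl2, −40 °C to rt
Reagents that add atoms: none
Why: Lewis-acid-promoted Diels–Alder reaction of an α,β-unsaturated δ-lactone with a 1,2-dialkyl diene: the alkyl-bearing terminus C9 should bond to the α-carbon C10 (ortho rule, as with 1-vinylcyclohexene), the endo transition state places the C9 side chain cis to C1 and C4, and approach anti to the C4 methyl fixes the absolute configuration of C5, C9 and C10.

**Step 10**
Reactants: 13 Diels–Alder lactone
Product: 15 10β-methyl lactone [as 13 with quaternary C10 carrying β-CH3 (C20)], via lithium enolate 14 (not isolated)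
Conditions: LiN(iPr)2, THF, −78 °C; then MeI, DMPU, −78 to −20 °C
Reagents that add atoms: iodomethane, CI
Why: Alkylation of the lactone enolate (only C10–H is acidic): iodomethane should enter the convex β face, anti to the adjacent 9α side chain, creating quaternary C10 with the methyl cis to H5 and keeping the cis ring fusion.

**Step 11**
Reactants: 15 10β-methyl lactone
Product: 17 hydroxy enone [C10–C1(=O)–CH=CH2 and C5–C4H(CH3)–C19H2OH on ring B], via magnesium lactolate 16 (not isolated)
Conditions: CH2=CHMgBr (1.2 equiv), THF, −78 to −40 °C; then sat. aq NH4Cl, −78 °C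
Reagents that add atoms: vinylmagnesium bromide, C=C[Mg]Br
Why: Single Grignard addition to an unenolisable α-quaternary lactone (acyl substitution stopping at the ketone stage), because the hindered lactolate 16 should persist until the cold quench.

**Step 12**
Reactants: 17 hydroxy enone
Product: 18 (1R)-diol [C10–C1H(OH)–CH=CH2 with 1β-H; C19H2OH]
Conditions: (S)-2-methyl-CBS-oxazaborolidine (0.5 equiv), catecholborane (3 equiv), toluene, −78 °C
Reagents that add atoms: none
Why: Corey–Bakshi–Shibata 1,2-reduction of the enone under reagent control, with the quaternary C10 group as the large and the vinyl group as the small substituent, should give the (1R)-carbinol that later dictates C4.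

**Step 13**
Reactants: 18 (1R)-diol
Product: 20 vinyl lactone [cis-fused δ-lactone C10–C1H(CH=CH2)–O–C19(=O)–C4H(CH3)–C5; 1R with the vinyl group on the ring-B (α) face; 10β-CH3; 5β-H], via lactol 19 (not isolated)
Conditions: TEMPO (20 mol%), PhI(OAc)2 (3 equiv), CH2Cl2, rt
Reagents that add atoms: none
Why: Oxidative lactonisation of a 1,5-diol: only the primary alcohol is oxidised, the aldehyde closes to lactol 19 with the C1 hydroxyl and is oxidised on to the lactone, leaving the C1 centre intact (the C4 configuration is of no consequence).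

**Step 14**
Reactants: 20 vinyl lactone
Product: 23 diene acid [ring A closed: C10–C1H=C2H–C3H2–C4(α-CH3)(β-CO2H)–C5; 7-ene; 10β-CH3; 5β-H; 9β-H; 9α-SC], via silyl ketene acetal 21 (not isolated), via silyl ester 22 (not isolated)
Conditions: LiN(iPr)2, TBSCl, HMPA, THF, −78 °C; then toluene, 110 °C; then 1 M HCl, THF, rt
Reagents that add atoms: none
Why: Deprotonation at C4 (the only α-hydrogen) with in situ O-silylation gives the cyclic silyl ketene acetal 21, in which C4=C19, the ring oxygen and the C1 vinyl group form an allyl vinyl ether; on heating, a concerted suprafacial [3,3]-sigmatropic shift makes C3–C4, breaks C1–O and leaves the C1=C2 alkene and silyl ester 22, which is hydrolysed to 23. The closest known reaction type is the Ireland–Claisen rearrangement of silyl enolates of 6-alkenyl δ-lactones to cyclohex-3-enecarboxylic acids. Ring A (C1–C2–C3–C4–C5–C10) is closed in the pericyclic mode through the boat-shaped six-membered transition state that the lactone ring enforces, C1 and C4 being bridged by C10–C5, O–C19 and C2=C3 as in a bicyclo[2.2.2]octane. The new quaternary centre C4 is controlled by the (1R)-carbinol carbon alone (self-immolative chirality transfer): the vinyl group sits on the ring-B (α) face of the lactone, so C3 bonds to the α face of C4 and the former lactone carbonyl C19 becomes the β-carboxyl, cis to the C10 methyl and H5, while the C4 configuration of 20 is irrelevant because C4 is trigonal in 21. The step needs complete transfer of this facial information, which the ring-fixed enolate geometry, the single accessible boat and the non-epimerisable C1 should secure; C5, C9, C10 and C13 are not touched.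

**Step 15**
Reactants: 23 diene acid
Product: 24 7-ene acid [ring A saturated; otherwise as 23]
Conditions: H2 (3 atm), RhCl(PPh3)3 (10 mol%), benzene–EtOH, rt
Reagents that add atoms: none
Why: Homogeneous catalytic hydrogenation with RhCl(PPh3)3 should reduce the cis-disubstituted C1=C2 bond much faster than the trisubstituted C7=C8 bond; no stereocentre is formed.

**Step 16**
Reactants: 24 7-ene acid
Product: 25 17-hydroxy-7-ene acid [C8–CH2OH]
Conditions: SeO2 (0.5 equiv), t-BuOOH (3 equiv), CH2Cl2, rt
Reagents that add atoms: selenium dioxide, O=[Se]=O; tert-butyl hydroperoxide, CC(C)(C)OO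
Why: SeO2 allylic oxidation (ene reaction then [2,3]-sigmatropic shift) of the 8-methyl group, the usual site in 7-ene drimane and labdane systems because the other allylic position on the substituted alkene terminus is the hindered C9 methine.

**Step 17**
Reactants: 25 17-hydroxy-7-ene acid
Product: 26 allyl 17-hydroxy-7-en-19-oate
Conditions: allyl bromide, K2CO3, DMF, rt
Reagents that add atoms: allyl bromide, C=CCBr
Why: SN2 O-alkylation of the carboxylate, insensitive to hindrance at C4, protects the acid for the Mitsunobu step while the alcohol is not alkylated under carbonate conditions.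

**Step 18**
Reactants: 26 allyl 17-hydroxy-7-en-19-oate
Product: 29 allyl 8(17)-en-19-oate [exocyclic C8=CH2; C7H2; side chain O-TBDPS], via sulfonylhydrazine adduct 27 (not isolated), via allylic diazene 28 (not isolated)
Conditions: PPh3, diethyl azodicarboxylate, 2-nitrobenzenesulfonylhydrazide, N-methylmorpholine, −30 °C to rt
Reagents that add atoms: none
Why: Reductive 1,3-transposition of an allylic alcohol: Mitsunobu displacement gives 27, loss of sulfinic acid gives diazene 28, and retro-ene loss of N2 moves the double bond from C7=C8 to exocyclic C8=C17 with hydrogen delivered to C7.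

**Step 19**
Reactants: 29 allyl 8(17)-en-19-oate
Product: 30 allyl 15-hydroxy-8(17)-en-19-oate
Conditions: Bu4NF, THF, rt
Reagents that add atoms: none
Why: Fluoride cleavage of the primary silyl ether frees the C15 alcohol; the allyl ester and the exocyclic alkene should be inert.

**Step 20**
Reactants: 31 caffeic acid
Product: 32 allyl (E)-3-[3,4-bis(allyloxy)phenyl]prop-2-enoate
Conditions: allyl bromide (3.5 equiv), K2CO3, DMF, 50 °C
Reagents that add atoms: allyl bromide, C=CCBr
Why: Williamson ether synthesis and carboxylate alkylation allylate all three acidic OH groups.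

**Step 21**
Reactants: 32 allyl (E)-3-[3,4-bis(allyloxy)phenyl]prop-2-enoate
Product: 33 (E)-3-[3,4-bis(allyloxy)phenyl]prop-2-enoic acid
Conditions: LiOH, THF–MeOH–H2O, rt; then 1 M HCl
Reagents that add atoms: lithium hydroxide, [Li+].[OH-]
Why: Saponification cleaves only the ester, since aryl allyl ethers are stable to hydroxide.

**Step 22**
Reactants: 30 allyl 15-hydroxy-8(17)-en-19-oate; 33 (E)-3-[3,4-bis(allyloxy)phenyl]prop-2-enoic acid
Product: 34 allyl 15-{[(E)-3-(3,4-bis(allyloxy)phenyl)prop-2-enoyl]oxy}-8(17)-en-19-oate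
Conditions: DCC, DMAP (cat.), CH2Cl2, 0 °C to rt
Reagents that add atoms: none
Why: Steglich esterification of the unhindered primary C15 alcohol; the hindered C19 allyl ester should not transacylate.

**Step 23**
Reactants: 34 allyl 15-{[(E)-3-(3,4-bis(allyloxy)phenyl)prop-2-enoyl]oxy}-8(17)-en-19-oate
Product: 35 (4S,5S,9R,10R,13S)-15-{[(E)-3-(3,4-dihydroxyphenyl)prop-2-enoyl]oxy}labd-8(17)-en-19-oic acid (target)
Conditions: Pd(PPh3)4 (10 mol%), morpholine (10 equiv), THF, rt, degassed
Reagents that add atoms: none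
Why: Tsuji–Trost deallylation: the allyl ester and both aryl allyl ethers are ionised to π-allyl complexes that morpholine traps, under neutral conditions that should leave the cinnamate ester, its (E) geometry and the exocyclic alkene untouched.

**Compound list**
1 | (S)-citronellol | CC(C)=CCC[C@H](C)CCO | starting material
2 | (S)-tert-butyl[(3,7-dimethyloct-6-en-1-yl)oxy]diphenylsilane | CC(C)=CCC[C@H](C)CCO[Si](c1ccccc1)(c1ccccc1)C(C)(C)C | intermediate
3 | ozonide of 2 (3,3-dimethyl-1,2,4-trioxolane with the chain at C5) | CC1(C)OOC(CC[C@H](C)CCO[Si](c2ccccc2)(c2ccccc2)C(C)(C)C)O1 | intermediate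
4 | (S)-6-[(tert-butyldiphenylsilyl)oxy]-4-methylhexanal | O=CCC[C@H](C)CCO[Si](c1ccccc1)(c1ccccc1)C(C)(C)C | intermediate
5 | (S,E)-8-[(tert-butyldiphenylsilyl)oxy]-2,6-dimethyloct-2-enal | O=C/C(C)=C/CC[C@H](C)CCO[Si](c1ccccc1)(c1ccccc1)C(C)(C)C | intermediate
6 | (S,E)-tert-butyl[(3,7-dimethylnona-6,8-dien-1-yl)oxy]diphenylsilane | C=C/C(C)=C/CC[C@H](C)CCO[Si](c1ccccc1)(c1ccccc1)C(C)(C)C | intermediate
7 | methyl (S)-3-hydroxy-2-methylpropanoate | COC(=O)[C@@H](C)CO | starting material
8 | methyl (S)-3-[(tert-butyldimethylsilyl)oxy]-2-methylpropanoate | COC(=O)[C@@H](C)CO[Si](C)(C)C(C)(C)C | intermediate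
9 | (S)-3-[(tert-butyldimethylsilyl)oxy]-2-methylpropanal | O=C[C@@H](C)CO[Si](C)(C)C(C)(C)C | intermediate
10 | methyl (R,Z)-5-[(tert-butyldimethylsilyl)oxy]-4-methylpent-2-enoate | COC(=O)/C=C\[C@@H](C)CO[Si](C)(C)C(C)(C)C | intermediate
11 | methyl (R,Z)-5-hydroxy-4-methylpent-2-enoate | COC(=O)/C=C\[C@@H](C)CO | intermediate
12 | (R)-5-methyl-5,6-dihydro-2H-pyran-2-one | O=C1C=C[C@@H](C)CO1 | intermediate
13 | Diels–Alder lactone (cis-fused; C1 carbonyl; 4β-CH3; 5β,9β,10β-H; 7-ene; 9α-SC) | CC1=CC[C@H]2[C@H](C(=O)OC[C@@H]2C)[C@@H]1CC[C@H](C)CCO[Si](c1ccccc1)(c1ccccc1)C(C)(C)C | intermediate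
14 | lithium enolate of 13 (C10=C1) | CC1=CC[C@H]2C(=C(O[Li])OC[C@@H]2C)[C@@H]1CC[C@H](C)CCO[Si](c1ccccc1)(c1ccccc1)C(C)(C)C | intermediate
15 | 10β-methyl lactone | CC1=CC[C@H]2[C@](C)(C(=O)OC[C@@H]2C)[C@@H]1CC[C@H](C)CCO[Si](c1ccccc1)(c1ccccc1)C(C)(C)C | intermediate
16 | bromomagnesium lactolate (vinyl adduct at C1 of 15) | CC1=CC[C@H]2[C@](C)(C(C=C)(O[Mg]Br)OC[C@@H]2C)[C@@H]1CC[C@H](C)CCO[Si](c1ccccc1)(c1ccccc1)C(C)(C)C | intermediate
17 | hydroxy enone (C1 vinyl ketone; C19 primary alcohol) | CC1=CC[C@H]([C@@H](C)CO)[C@](C)(C(=O)C=C)[C@@H]1CC[C@H](C)CCO[Si](c1ccccc1)(c1ccccc1)C(C)(C)C | intermediate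
18 | (1R)-diol (C1 allylic carbinol; C19 primary alcohol) | CC1=CC[C@H]([C@@H](C)CO)[C@](C)([C@H](O)C=C)[C@@H]1CC[C@H](C)CCO[Si](c1ccccc1)(c1ccccc1)C(C)(C)C | intermediate
19 | lactol (C19 hemiacetal closed on the C1 oxygen) | CC1=CC[C@H]2[C@](C)([C@@H](C=C)OC(O)[C@@H]2C)[C@@H]1CC[C@H](C)CCO[Si](c1ccccc1)(c1ccccc1)C(C)(C)C | intermediate
20 | vinyl lactone (C19 carbonyl; ring O on C1; 1R) | CC1=CC[C@H]2[C@](C)([C@@H](C=C)OC(=O)[C@@H]2C)[C@@H]1CC[C@H](C)CCO[Si](c1ccccc1)(c1ccccc1)C(C)(C)C | intermediate
21 | cyclic tert-butyldimethylsilyl ketene acetal of 20 (C4=C19) | CC1=CC[C@H]2[C@](C)([C@@H](C=C)OC(O[Si](C)(C)C(C)(C)C)=C2C)[C@@H]1CC[C@H](C)CCO[Si](c1ccccc1)(c1ccccc1)C(C)(C)C | intermediate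
22 | tert-butyldimethylsilyl ester of 23 | CC1=CC[C@H]2[C@](C)(C=CC[C@]2(C)C(=O)O[Si](C)(C)C(C)(C)C)[C@@H]1CC[C@H](C)CCO[Si](c1ccccc1)(c1ccccc1)C(C)(C)C | intermediate
23 | 1,7-diene acid (4β-CO2H; 4α-CH3; 10β-CH3; 5β,9β-H) | CC1=CC[C@H]2[C@](C)(C=CC[C@]2(C)C(=O)O)[C@@H]1CC[C@H](C)CCO[Si](c1ccccc1)(c1ccccc1)C(C)(C)C | intermediate
24 | 7-ene acid | CC1=CC[C@H]2[C@](C)(CCC[C@]2(C)C(=O)O)[C@@H]1CC[C@H](C)CCO[Si](c1ccccc1)(c1ccccc1)C(C)(C)C | intermediate
25 | 17-hydroxy-7-ene acid | OCC1=CC[C@H]2[C@](C)(CCC[C@]2(C)C(=O)O)[C@@H]1CC[C@H](C)CCO[Si](c1ccccc1)(c1ccccc1)C(C)(C)C | intermediate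
26 | allyl 17-hydroxy-7-en-19-oate | OCC1=CC[C@H]2[C@](C)(CCC[C@]2(C)C(=O)OCC=C)[C@@H]1CC[C@H](C)CCO[Si](c1ccccc1)(c1ccccc1)C(C)(C)C | intermediate
27 | N-(C17-allylic)-N-(2-nitrobenzenesulfonyl)hydrazine | NN(CC1=CC[C@H]2[C@](C)(CCC[C@]2(C)C(=O)OCC=C)[C@@H]1CC[C@H](C)CCO[Si](c1ccccc1)(c1ccccc1)C(C)(C)C)S(=O)(=O)c1ccccc1[N+](=O)[O-] | intermediate
28 | allylic diazene (C17–N=NH) | N=NCC1=CC[C@H]2[C@](C)(CCC[C@]2(C)C(=O)OCC=C)[C@@H]1CC[C@H](C)CCO[Si](c1ccccc1)(c1ccccc1)C(C)(C)C | intermediate
29 | allyl 15-(TBDPS-oxy)-8(17)-en-19-oate | C=C1CC[C@H]2[C@](C)(CCC[C@]2(C)C(=O)OCC=C)[C@@H]1CC[C@H](C)CCO[Si](c1ccccc1)(c1ccccc1)C(C)(C)C | intermediate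
30 | allyl 15-hydroxy-8(17)-en-19-oate | C=C1CC[C@H]2[C@](C)(CCC[C@]2(C)C(=O)OCC=C)[C@@H]1CC[C@H](C)CCO | intermediate
31 | caffeic acid | OC(=O)/C=C/c1ccc(O)c(O)c1 | starting material
32 | allyl (E)-3-[3,4-bis(allyloxy)phenyl]prop-2-enoate | C=CCOC(=O)/C=C/c1ccc(OCC=C)c(OCC=C)c1 | intermediate
33 | (E)-3-[3,4-bis(allyloxy)phenyl]prop-2-enoic acid | OC(=O)/C=C/c1ccc(OCC=C)c(OCC=C)c1 | intermediate
34 | tris-allyl-protected target | C=C1CC[C@H]2[C@](C)(CCC[C@]2(C)C(=O)OCC=C)[C@@H]1CC[C@H](C)CCOC(=O)/C=C/c1ccc(OCC=C)c(OCC=C)c1 | intermediate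
35 | (4S,5S,9R,10R,13S)-15-{[(E)-3-(3,4-dihydroxyphenyl)prop-2-enoyl]oxy}labd-8(17)-en-19-oic acid | C=C1CC[C@H]2[C@](C)(CCC[C@]2(C)C(=O)O)[C@@H]1CC[C@H](C)CCOC(=O)/C=C/c1ccc(O)c(O)c1 | target

**Totals**
Total step count: 23. Longest linear sequence: 17 steps (steps 1–4 or 5–8, then 9–19, 22 and 23).

**Steps most likely to fail, with fallbacks**

Step 14 (key step). The enforced boat transition state is crowded, because the vinyl bridge nearly eclipses C9 and its side chain. The rearrangement may therefore be slow, and C-silylation or thermal decomposition of the ketene acetal may compete. The fallback sets out from 17 and returns at 23. Oxidation of the primary alcohol with TEMPO/PhI(OAc)2 in aqueous MeCN should give the keto acid F1, and K2CO3/allyl bromide the allyl keto ester F2. Deprotonation at C4 with KN(SiMe3)2 at −78 °C then triggers a 6-endo-trig intramolecular Michael addition of the ester enolate onto the vinyl ketone (C4 to C3), and the resulting C1–C2 enolate is trapped with PhNTf2 as the ring-A enol triflate F3. Allylic strain (H5 in the enolate plane) should favour the β-carboxyl isomer, and any C4 epimer would be separated here. Pd(PPh3)4, HCO2H and Et3N in DMF then reduce the triflate to the C1=C2 alkene and cleave the allyl ester in one operation to give 23.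

Step 9. The lactone is a sluggish dienophile, so Lewis-acid-induced diene oligomerisation may outrun the cycloaddition, and regio-, endo or facial selectivity may be incomplete. The fallback sets out from 12 and 6 and returns at 13. Bromine addition to 12 gives the dibromide F4 (not isolated), which Et3N dehydrobrominates to the more reactive (R)-3-bromo-5-methyl-5,6-dihydro-2H-pyran-2-one F5. Its cycloaddition with 6 (toluene, 110 °C, or Me2AlCl) should give the 10-bromo adduct F6 with the same regiochemistry and facial sense. Bu3SnH with azobisisobutyronitrile removes the bromine to give 13; the C10 configuration formed here does not matter because step 10 enolises that centre.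

Step 12. Reagent control at the hindered α-quaternary ketone may be insufficient (substrate bias against the catalyst), and 1,4-reduction or hydroboration may compete. The fallback sets out from 15 and returns at 18. Single addition of LiC≡CSiMe3 to the lactone at −78 °C should give the hydroxy ynone F7. Asymmetric transfer hydrogenation with RuCl(p-cymene)[(S,S)-TsDPEN] in iPrOH, in which the alkynyl group takes the place of the aryl group in the usual model, should give the propargylic alcohol F8 with the same C1 configuration as 18. K2CO3 in MeOH removes the silyl group to give the terminal alkyne F9, and semihydrogenation (H2, Pd/CaCO3 poisoned with Pb(OAc)2, quinoline) gives 18.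

**Further compounds**
F1 | step 14 | keto acid (C1 vinyl ketone; C19 acid; ring A open) | CC1=CC[C@H]([C@@H](C)C(=O)O)[C@](C)(C(=O)C=C)[C@@H]1CC[C@H](C)CCO[Si](c1ccccc1)(c1ccccc1)C(C)(C)C
F2 | step 14 | allyl keto ester | CC1=CC[C@H]([C@@H](C)C(=O)OCC=C)[C@](C)(C(=O)C=C)[C@@H]1CC[C@H](C)CCO[Si](c1ccccc1)(c1ccccc1)C(C)(C)C
F3 | step 14 | ring-A enol triflate (C1(OTf)=C2; C19 allyl ester) | CC1=CC[C@H]2[C@](C)(C(OS(=O)(=O)C(F)(F)F)=CC[C@]2(C)C(=O)OCC=C)[C@@H]1CC[C@H](C)CCO[Si](c1ccccc1)(c1ccccc1)C(C)(C)C
F4 | step 9 | (5S)-3,4-dibromo-5-methyltetrahydro-2H-pyran-2-one | O=C1C(Br)C(Br)[C@@H](C)CO1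
F5 | step 9 | (R)-3-bromo-5-methyl-5,6-dihydro-2H-pyran-2-one | O=C1C(Br)=C[C@@H](C)CO1
F6 | step 9 | 10-bromo Diels–Alder lactone | CC1=CC[C@H]2[C@](Br)(C(=O)OC[C@@H]2C)[C@@H]1CC[C@H](C)CCO[Si](c1ccccc1)(c1ccccc1)C(C)(C)C
F7 | step 12 | hydroxy ynone (C1 ketone with trimethylsilylethynyl) | CC1=CC[C@H]([C@@H](C)CO)[C@](C)(C(=O)C#C[Si](C)(C)C)[C@@H]1CC[C@H](C)CCO[Si](c1ccccc1)(c1ccccc1)C(C)(C)C
F8 | step 12 | silylated propargylic diol | CC1=CC[C@H]([C@@H](C)CO)[C@](C)([C@H](O)C#C[Si](C)(C)C)[C@@H]1CC[C@H](C)CCO[Si](c1ccccc1)(c1ccccc1)C(C)(C)C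
F9 | step 12 | terminal propargylic diol | CC1=CC[C@H]([C@@H](C)CO)[C@](C)([C@H](O)C#C)[C@@H]1CC[C@H](C)CCO[Si](c1ccccc1)(c1ccccc1)C(C)(C)C
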